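**Retrosynthetic overview**
1. Target ⇐ hydrolysis of the methyl ester and aryl pivalate; equatorial C3–Br from the axial C3 alcohol with inversion; that alcohol from the C3 ketone; side-chain alkene by Wittig reaction on the C4 chain aldehyde.
2. C11–aryl bond ⇐ Negishi coupling of a C11 alkylzinc with methyl 3-bromo-5-iodo-4-(pivaloyloxy)benzoate; the C11 zinc from the C9 ester (reduction, iodide).
3. C8=C12 methylidene and C9–H ⇐ deconjugation of the C8=C9 ester; trans ring fusion ⇐ hydrogenation of C5=C6.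
4. Ring B ⇐ Diels–Alder reaction. The feature used: quaternary C10 is flanked in ring B by C9 and C8, whose substituents C11 and C12 are the ester carbon and the methyl of but-2-ynoate, while C5–C6–C7 are a ring A carbon plus a vinyl group; ring B is therefore diene C10=C5–C6=C7 plus C9≡C8.
5. Ring A diene ⇐ Stille vinylation of an enol triflate, C10 methylation, enzymatic desymmetrisation (C3, C4) of 2-allyl-2-methylcyclohexane-1,3-dione. Ring order: ring A (from the dione), then ring B (step 9); the arene is brought in intact.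

Key step: step 9

Assumption: a ketoreductase giving the (2S,3R) ketol 3 is taken from a commercial enzyme panel by screening, since stereodivergent enzymatic reduction of 2,2-disubstituted cyclohexane-1,3-diones is established; atoms carry terpenoid numbers (ring A = C1–C5 and C10, ring B = C5–C10, C11 benzylic, C12 methylidene) and TBS = tert-butyldimethylsilyl.

**Route**

Step 1
Reactants: 1 2-methylcyclohexane-1,3-dione
Product: 2 2-methyl-2-(prop-2-en-1-yl)cyclohexane-1,3-dione
Conditions: allyl bromide, NaOH (1 M aq), rt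
Reagents that add atoms: allyl bromide, C=CCBr
Why: C-alkylation of the 1,3-dione enolate with an allylic halide is dependable (an unactivated 3-silyloxypropyl halide would alkylate mainly on oxygen), and any O-allyl enol ether returns 2 on warming by Claisen rearrangement.

Step 2
Reactants: 2 2-allyl-2-methylcyclohexane-1,3-dione
Product: 3 (2S,3R)-3-hydroxy-2-methyl-2-(prop-2-en-1-yl)cyclohexan-1-one (hydroxyl cis to methyl)
Conditions: ketoreductase (R-selective), NADP+ (cat.), i-PrOH, KH2PO4/K2HPO4 buffer pH 7, 30 °C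
Reagents that add atoms: none
Why: Enzymatic desymmetrising carbonyl reduction of a prochiral 2,2-disubstituted 1,3-dione: the choice between the two enantiotopic carbonyl groups sets the quaternary centre (future C4) and the face of hydride delivery sets the carbinol (future C3), the enzyme being selected for hydroxyl cis to methyl.

Step 3
Reactants: 3 (2S,3R) ketol
Product: 4 (2S,3R)-3-[(TBS)oxy]-2-methyl-2-(prop-2-en-1-yl)cyclohexan-1-one
Conditions: TBSOTf, 2,6-lutidine, CH2Cl2, −78 → 0 °C
Reagents that add atoms: tert-butyldimethylsilyl trifluoromethanesulfonate, CC(C)(C)[Si](C)(C)OS(=O)(=O)C(F)(F)F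
Why: A silyl triflate with a hindered pyridine base silylates the neopentyl secondary alcohol without retro-aldol cleavage of the β-hydroxy ketone, and no stereocentre is touched.

Step 4
Reactants: 4 silyl ether of the ketol
Product: 6 (2S,3R)-3-[(TBS)oxy]-2-(3-hydroxypropyl)-2-methylcyclohexan-1-one, via B-alkyl-9-BBN adduct 5 (not isolated)
Conditions: 9-BBN, THF, 0 °C → rt; then NaOH (aq), H2O2, 0 °C
Reagents that add atoms: hydrogen peroxide, OO
Why: Hydroboration–oxidation: 9-BBN adds boron to the terminal carbon of the monosubstituted alkene much faster than it reduces the hindered ketone, and oxidation gives the primary alcohol.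

Step 5
Reactants: 6 primary alcohol
Product: 7 (2S,3R)-3-[(TBS)oxy]-2-{3-[(TBS)oxy]propyl}-2-methylcyclohexan-1-one
Conditions: TBSCl, imidazole, DMF, rt
Reagents that add atoms: tert-butyldimethylsilyl chloride, CC(C)(C)[Si](C)(C)Cl
Why: Standard silylation of a primary alcohol.

Step 6
Reactants: 7 bis-silyl ketone
Product: 9 (2S,3R)-3-[(TBS)oxy]-2-{3-[(TBS)oxy]propyl}-2,6-dimethylcyclohexan-1-one (both C6 epimers), via lithium enolate 8 (not isolated)
Conditions: LiN(i-Pr)2, THF, −78 °C; MeI, −78 → −20 °C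
Reagents that add atoms: iodomethane, CI
Why: Kinetic enolate alkylation: only C6 carries α-hydrogens (the other α-carbon is quaternary), so the methyl enters at the future C10, and the mixed configuration there is of no consequence because the centre becomes sp2 in step 7.

Step 7
Reactants: 9 methyl ketone
Product: 11 (5R,6S)-5-[(TBS)oxy]-6-{3-[(TBS)oxy]propyl}-2,6-dimethylcyclohex-1-en-1-yl trifluoromethanesulfonate, via potassium enolate 10 (not isolated)
Conditions: KN(SiMe3)2, THF, −78 → 0 °C; PhNTf2, −78 °C → rt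
Reagents that add atoms: N-phenylbis(trifluoromethanesulfonimide), O=S(=O)(N(c1ccccc1)S(=O)(=O)C(F)(F)F)C(F)(F)F
Why: Enol triflate formation: the single enolisable position gives only the tetrasubstituted enolate, which is trapped on oxygen.

Step 8
Reactants: 11 enol triflate
Product: 12 ring A diene, (1R,2R)-1-[(TBS)oxy]-2-{3-[(TBS)oxy]propyl}-3-ethenyl-2,4-dimethylcyclohex-3-ene (silyloxy group cis to the quaternary methyl)
Conditions: CH2=CHSnBu3, Pd(PPh3)4 (cat.), LiCl, THF, 65 °C
Reagents that add atoms: tributyl(vinyl)stannane, C=C[Sn](CCCC)(CCCC)CCCC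
Why: Stille coupling of a hindered cyclohexenyl triflate with a vinylstannane, with chloride assisting the transmetalation, is established for 2,6,6-trisubstituted cyclohexenyl triflates.

Step 9
Reactants: 12 ring A diene; 13 methyl but-2-ynoate
Product: 14 methyl (5R,6R,8aR)-6-[(TBS)oxy]-5-{3-[(TBS)oxy]propyl}-2,5,8a-trimethyl-3,5,6,7,8,8a-hexahydronaphthalene-1-carboxylate (5,8-diene in terpenoid numbering; C10 methyl cis to C4 methyl)
Conditions: 13 (5 equiv), BHT (cat.), CH2Cl2, 12 kbar, 45 °C
Reagents that add atoms: none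
Why: Concerted, asynchronous, suprafacial [4+2] cycloaddition of the C10=C5–C6=C7 diene with the ynoate C9≡C8; the closest known reaction type is the Diels–Alder reaction of 2-vinyl-1,3,3-trimethylcyclohexene-type dienes with acetylenic esters used to build drimane decalins. Ring B (C5–C10) closes in the bimolecular event itself, as a six-membered 1,4-cyclohexadiene annulated onto ring A through the new C7–C8 and C9–C10 bonds. The regiochemistry needed (ester carbon on C9 next to C10) follows from the polarisation of both partners: the unsubstituted terminus C7 carries the largest HOMO coefficient and bonds to the electrophilic β-carbon of the ynoate. The one new stereocentre, quaternary C10, is controlled by the diene face: with the C3 silyl ether equatorial the C4 methyl is pseudoaxial on ring A, the ynoate adds to the opposite face, and the C10 methyl therefore ends cis to the C4 methyl, whereas the other half-chair would place the bulky silyloxy group axial on the very face it opens. Pressure is used in place of strong heating because the methyl on C10 twists the diene out of its s-cis form and the ynoate is a weak dienophile, so the negative activation volume should give rate below the temperature at which the diene suffers a 1,5-hydrogen shift. An alkyne dienophile raises no endo or exo question and leaves the C8=C9 enoate for the later deconjugation.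

Step 10
Reactants: 14 Diels–Alder adduct
Product: 15 methyl (4aS,5R,6R,8aR)-6-[(TBS)oxy]-5-{3-[(TBS)oxy]propyl}-2,5,8a-trimethyl-3,4,4a,5,6,7,8,8a-octahydronaphthalene-1-carboxylate (trans-fused, C8=C9 retained)
Conditions: H2 (1 atm), 10% Pd/C, EtOAc, rt
Reagents that add atoms: none
Why: Heterogeneous hydrogenation reduces the trisubstituted C5=C6 bond in preference to the tetrasubstituted conjugated C8=C9 bond and delivers hydrogen to the face opposite the C4 and C10 methyls, which sets C5 with the trans ring fusion.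

Step 11
Reactants: 15 conjugated ester
Product: 17 methyl (1R,4aS,5R,6R,8aR)-6-[(TBS)oxy]-5-{3-[(TBS)oxy]propyl}-5,8a-dimethyl-2-methylidenedecahydronaphthalene-1-carboxylate, via lithium dienolate 16 (not isolated)
Conditions: LiN(i-Pr)2, HMPA, THF, −78 °C; then AcOH, THF, −78 °C
Reagents that add atoms: none
Why: Deconjugative protonation of an extended ester enolate: the amide base removes a proton from the C12 methyl, the γ-position syn to the ester, and kinetic protonation of the dienolate at C9 takes place anti to the axial C10 methyl, giving the equatorial ester and the C8 methylidene.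

Step 12
Reactants: 17 methylidene ester
Product: 18 [(1R,4aS,5R,6R,8aR)-6-[(TBS)oxy]-5-{3-[(TBS)oxy]propyl}-5,8a-dimethyl-2-methylidenedecahydronaphthalen-1-yl]methanol
Conditions: i-Bu2AlH, CH2Cl2, −78 → 0 °C
Reagents that add atoms: none
Why: Hydride reduction of the ester to the primary alcohol, after which C9 can no longer epimerise or reconjugate.

Step 13
Reactants: 18 C11 alcohol
Product: 19 (1R,4aS,5R,6R,8aR)-6-[(TBS)oxy]-5-{3-[(TBS)oxy]propyl}-1-(iodomethyl)-5,8a-dimethyl-2-methylidenedecahydronaphthalene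
Conditions: I2, PPh3, imidazole, CH2Cl2, 0 °C → rt
Reagents that add atoms: iodine, II
Why: Iodination of a primary alcohol through its oxyphosphonium salt (Appel-type, Garegg–Samuelsson conditions).

Step 14
Reactants: 20 methyl 3-bromo-4-hydroxybenzoate
Product: 21 methyl 3-bromo-4-hydroxy-5-iodobenzoate
Conditions: N-iodosuccinimide, CF3CO2H (cat.), MeCN, rt
Reagents that add atoms: N-iodosuccinimide, O=C1CCC(=O)N1I
Why: Electrophilic aromatic iodination at the only free position ortho to the phenol.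

Step 15
Reactants: 21 iodophenol
Product: 22 methyl 3-bromo-4-[(2,2-dimethylpropanoyl)oxy]-5-iodobenzoate
Conditions: t-BuCOCl, Et3N, DMAP (cat.), CH2Cl2, rt
Reagents that add atoms: pivaloyl chloride, CC(C)(C)C(=O)Cl
Why: Acylation of the phenol as a hindered ester that tolerates the organozinc, acidic fluoride, ylide and hydride steps and falls off in the final saponification.

Step 16
Reactants: 19 C11 iodide; 22 aryl iodide
Product: 24 methyl 3-bromo-5-{[(1R,4aS,5R,6R,8aS)-6-[(TBS)oxy]-5-{3-[(TBS)oxy]propyl}-5,8a-dimethyl-2-methylidenedecahydronaphthalen-1-yl]methyl}-4-[(2,2-dimethylpropanoyl)oxy]benzoate, via alkylzinc iodide 23 (not isolated)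
Conditions: Zn dust, LiCl, THF, 40 °C; then 22 (1.2 equiv), PdCl2(dppf) (cat.), THF, rt
Reagents that add atoms: none
Why: Zinc insertion into the primary iodide followed by Negishi coupling: oxidative addition of zerovalent palladium takes place at C–I much faster than at C–Br, and the organozinc tolerates both esters.

Step 17
Reactants: 24 coupled bis-silyl ether
Product: 25 methyl 3-bromo-5-{[(1R,4aS,5R,6R,8aS)-6-hydroxy-5-(3-hydroxypropyl)-5,8a-dimethyl-2-methylidenedecahydronaphthalen-1-yl]methyl}-4-[(2,2-dimethylpropanoyl)oxy]benzoate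
Conditions: HF (48% aq), MeCN, rt
Reagents that add atoms: none
Why: Acidic fluoride cleaves both silyl ethers and leaves the aryl pivalate, which basic fluoride would remove.

Step 18
Reactants: 25 diol
Product: 26 methyl 3-bromo-5-{[(1R,4aS,5R,8aS)-5,8a-dimethyl-2-methylidene-6-oxo-5-(3-oxopropyl)decahydronaphthalen-1-yl]methyl}-4-[(2,2-dimethylpropanoyl)oxy]benzoate
Conditions: Dess–Martin periodinane, NaHCO3, CH2Cl2, rt
Reagents that add atoms: none
Why: Dess–Martin oxidation of the primary and the secondary alcohol under buffered conditions; the keto aldehyde is used at once.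

Step 19
Reactants: 26 keto aldehyde
Product: 27 methyl 3-bromo-5-{[(1R,4aS,5R,8aS)-5,8a-dimethyl-2-methylidene-5-(4-methylpent-3-en-1-yl)-6-oxodecahydronaphthalen-1-yl]methyl}-4-[(2,2-dimethylpropanoyl)oxy]benzoate
Conditions: i-PrPPh3+ I−, n-BuLi, THF, 0 °C; then 26, −78 → 0 °C
Reagents that add atoms: isopropyltriphenylphosphonium iodide, CC(C)[P+](c1ccccc1)(c1ccccc1)c1ccccc1.[I-]
Why: Wittig olefination: the non-stabilised ylide reacts with the aldehyde at low temperature and leaves the hindered neopentyl C3 ketone and the esters untouched, and no alkene geometry arises.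

Step 20
Reactants: 27 C3 ketone
Product: 28 methyl 3-bromo-5-{[(1R,4aS,5R,6S,8aS)-6-hydroxy-5,8a-dimethyl-2-methylidene-5-(4-methylpent-3-en-1-yl)decahydronaphthalen-1-yl]methyl}-4-[(2,2-dimethylpropanoyl)oxy]benzoate (axial C3 hydroxyl)
Conditions: LiBH(s-Bu)3, THF, −78 °C; aq. NH4Cl
Reagents that add atoms: none
Why: The bulky hydride attacks the C3 ketone along the equatorial trajectory, away from the axial hydrogens on C1 and C5, and should give the axial alcohol (hydroxyl trans to the C4 methyl), the usual outcome with 4,4-disubstituted 3-keto decalins.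

Step 21
Reactants: 28 axial C3 alcohol
Product: 29 methyl 3-bromo-5-{[(1R,4aS,5R,6R,8aS)-6-bromo-5,8a-dimethyl-2-methylidene-5-(4-methylpent-3-en-1-yl)decahydronaphthalen-1-yl]methyl}-4-[(2,2-dimethylpropanoyl)oxy]benzoate (equatorial C3 bromide)
Conditions: CBr4, PPh3, PhMe, 60 °C
Reagents that add atoms: carbon tetrabromide, BrC(Br)(Br)Br
Why: Appel bromination: bromide displaces the oxyphosphonium group with inversion (SN2), which turns the axial C3–O bond into the equatorial C3–Br bond of the target.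

Step 22
Reactants: 29 bromide (methyl ester, aryl pivalate)
Product: 30 callophycoic acid H, 3-bromo-5-{[(1R,4aS,5R,6R,8aS)-6-bromo-5,8a-dimethyl-2-methylidene-5-(4-methylpent-3-en-1-yl)decahydronaphthalen-1-yl]methyl}-4-hydroxybenzoic acid
Conditions: LiOH, THF/MeOH/H2O, 40 °C; then aq. HCl to pH 3
Reagents that add atoms: lithium hydroxide, [Li+].[OH-]
Why: Saponification cleaves the methyl ester and the aryl pivalate in one operation, and the equatorial neopentyl bromide has no antiperiplanar hydrogen and resists elimination and substitution.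

**Compound list**
1 | 2-methylcyclohexane-1,3-dione | CC1C(=O)CCCC1=O | starting material
2 | 2-methyl-2-(prop-2-en-1-yl)cyclohexane-1,3-dione | C=CCC1(C)C(=O)CCCC1=O | intermediate
3 | (2S,3R)-3-hydroxy-2-methyl-2-(prop-2-en-1-yl)cyclohexan-1-one | O=C1[C@@](C)(CC=C)[C@H](O)CCC1 | intermediate
4 | (2S,3R)-3-[(TBS)oxy]-2-methyl-2-(prop-2-en-1-yl)cyclohexan-1-one | O=C1[C@@](C)(CC=C)[C@H](O[Si](C)(C)C(C)(C)C)CCC1 | intermediate
5 | B-alkyl-9-BBN adduct of 4 (boron on the terminal carbon of the former allyl group) | O=C1[C@@](C)(CCCB2C3CCCC2CCC3)[C@H](O[Si](C)(C)C(C)(C)C)CCC1 | intermediate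
6 | (2S,3R)-3-[(TBS)oxy]-2-(3-hydroxypropyl)-2-methylcyclohexan-1-one | O=C1[C@@](C)(CCCO)[C@H](O[Si](C)(C)C(C)(C)C)CCC1 | intermediate
7 | (2S,3R)-3-[(TBS)oxy]-2-{3-[(TBS)oxy]propyl}-2-methylcyclohexan-1-one | O=C1[C@@](C)(CCCO[Si](C)(C)C(C)(C)C)[C@H](O[Si](C)(C)C(C)(C)C)CCC1 | intermediate
8 | lithium enolate of 7 (C1=C6) | [Li]OC=1[C@@](C)(CCCO[Si](C)(C)C(C)(C)C)[C@H](O[Si](C)(C)C(C)(C)C)CCC=1 | intermediate
9 | (2S,3R)-3-[(TBS)oxy]-2-{3-[(TBS)oxy]propyl}-2,6-dimethylcyclohexan-1-one (C6 epimers) | O=C1[C@@](C)(CCCO[Si](C)(C)C(C)(C)C)[C@H](O[Si](C)(C)C(C)(C)C)CCC1C | intermediate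
10 | potassium enolate of 9 (tetrasubstituted C1=C6) | [K]OC=1[C@@](C)(CCCO[Si](C)(C)C(C)(C)C)[C@H](O[Si](C)(C)C(C)(C)C)CCC=1C | intermediate
11 | (5R,6S)-5-[(TBS)oxy]-6-{3-[(TBS)oxy]propyl}-2,6-dimethylcyclohex-1-en-1-yl trifluoromethanesulfonate | FC(F)(F)S(=O)(=O)OC=1[C@@](C)(CCCO[Si](C)(C)C(C)(C)C)[C@H](O[Si](C)(C)C(C)(C)C)CCC=1C | intermediate
12 | ring A diene, (1R,2R)-1-[(TBS)oxy]-2-{3-[(TBS)oxy]propyl}-3-ethenyl-2,4-dimethylcyclohex-3-ene | C=CC=1[C@@](C)(CCCO[Si](C)(C)C(C)(C)C)[C@H](O[Si](C)(C)C(C)(C)C)CCC=1C | intermediate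
13 | methyl but-2-ynoate | CC#CC(=O)OC | starting material
14 | methyl (5R,6R,8aR)-6-[(TBS)oxy]-5-{3-[(TBS)oxy]propyl}-2,5,8a-trimethyl-3,5,6,7,8,8a-hexahydronaphthalene-1-carboxylate | CC=1CC=C2[C@@](C)(CCCO[Si](C)(C)C(C)(C)C)[C@H](O[Si](C)(C)C(C)(C)C)CC[C@@]2(C)C=1C(=O)OC | intermediate
15 | methyl (4aS,5R,6R,8aR)-6-[(TBS)oxy]-5-{3-[(TBS)oxy]propyl}-2,5,8a-trimethyl-3,4,4a,5,6,7,8,8a-octahydronaphthalene-1-carboxylate | CC=1CC[C@@H]2[C@@](C)(CCCO[Si](C)(C)C(C)(C)C)[C@H](O[Si](C)(C)C(C)(C)C)CC[C@@]2(C)C=1C(=O)OC | intermediate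
16 | lithium dienolate of 15 (C12=C8, C9=C11) | C=C1CC[C@@H]2[C@@](C)(CCCO[Si](C)(C)C(C)(C)C)[C@H](O[Si](C)(C)C(C)(C)C)CC[C@@]2(C)C1=C(OC)O[Li] | intermediate
17 | methyl (1R,4aS,5R,6R,8aR)-6-[(TBS)oxy]-5-{3-[(TBS)oxy]propyl}-5,8a-dimethyl-2-methylidenedecahydronaphthalene-1-carboxylate | C=C1CC[C@@H]2[C@@](C)(CCCO[Si](C)(C)C(C)(C)C)[C@H](O[Si](C)(C)C(C)(C)C)CC[C@@]2(C)[C@@H]1C(=O)OC | intermediate
18 | [(1R,4aS,5R,6R,8aR)-6-[(TBS)oxy]-5-{3-[(TBS)oxy]propyl}-5,8a-dimethyl-2-methylidenedecahydronaphthalen-1-yl]methanol | C=C1CC[C@@H]2[C@@](C)(CCCO[Si](C)(C)C(C)(C)C)[C@H](O[Si](C)(C)C(C)(C)C)CC[C@@]2(C)[C@@H]1CO | intermediate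
19 | (1R,4aS,5R,6R,8aR)-6-[(TBS)oxy]-5-{3-[(TBS)oxy]propyl}-1-(iodomethyl)-5,8a-dimethyl-2-methylidenedecahydronaphthalene | C=C1CC[C@@H]2[C@@](C)(CCCO[Si](C)(C)C(C)(C)C)[C@H](O[Si](C)(C)C(C)(C)C)CC[C@@]2(C)[C@@H]1CI | intermediate
20 | methyl 3-bromo-4-hydroxybenzoate | COC(=O)c1ccc(O)c(Br)c1 | starting material
21 | methyl 3-bromo-4-hydroxy-5-iodobenzoate | COC(=O)c1cc(Br)c(O)c(I)c1 | intermediate
22 | methyl 3-bromo-4-[(2,2-dimethylpropanoyl)oxy]-5-iodobenzoate | COC(=O)c1cc(Br)c(OC(=O)C(C)(C)C)c(I)c1 | intermediate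
23 | alkylzinc iodide from 19 (zinc on C11) | C=C1CC[C@@H]2[C@@](C)(CCCO[Si](C)(C)C(C)(C)C)[C@H](O[Si](C)(C)C(C)(C)C)CC[C@@]2(C)[C@@H]1C[Zn]I | intermediate
24 | methyl 3-bromo-5-{[(1R,4aS,5R,6R,8aS)-6-[(TBS)oxy]-5-{3-[(TBS)oxy]propyl}-5,8a-dimethyl-2-methylidenedecahydronaphthalen-1-yl]methyl}-4-[(2,2-dimethylpropanoyl)oxy]benzoate | C=C1CC[C@@H]2[C@@](C)(CCCO[Si](C)(C)C(C)(C)C)[C@H](O[Si](C)(C)C(C)(C)C)CC[C@@]2(C)[C@@H]1Cc1cc(C(=O)OC)cc(Br)c1OC(=O)C(C)(C)C | intermediate
25 | methyl 3-bromo-5-{[(1R,4aS,5R,6R,8aS)-6-hydroxy-5-(3-hydroxypropyl)-5,8a-dimethyl-2-methylidenedecahydronaphthalen-1-yl]methyl}-4-[(2,2-dimethylpropanoyl)oxy]benzoate | C=C1CC[C@@H]2[C@@](C)(CCCO)[C@H](O)CC[C@@]2(C)[C@@H]1Cc1cc(C(=O)OC)cc(Br)c1OC(=O)C(C)(C)C | intermediate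
26 | methyl 3-bromo-5-{[(1R,4aS,5R,8aS)-5,8a-dimethyl-2-methylidene-6-oxo-5-(3-oxopropyl)decahydronaphthalen-1-yl]methyl}-4-[(2,2-dimethylpropanoyl)oxy]benzoate | C=C1CC[C@@H]2[C@@](C)(CCC=O)C(=O)CC[C@@]2(C)[C@@H]1Cc1cc(C(=O)OC)cc(Br)c1OC(=O)C(C)(C)C | intermediate
27 | methyl 3-bromo-5-{[(1R,4aS,5R,8aS)-5,8a-dimethyl-2-methylidene-5-(4-methylpent-3-en-1-yl)-6-oxodecahydronaphthalen-1-yl]methyl}-4-[(2,2-dimethylpropanoyl)oxy]benzoate | C=C1CC[C@@H]2[C@@](C)(CCC=C(C)C)C(=O)CC[C@@]2(C)[C@@H]1Cc1cc(C(=O)OC)cc(Br)c1OC(=O)C(C)(C)C | intermediate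
28 | methyl 3-bromo-5-{[(1R,4aS,5R,6S,8aS)-6-hydroxy-5,8a-dimethyl-2-methylidene-5-(4-methylpent-3-en-1-yl)decahydronaphthalen-1-yl]methyl}-4-[(2,2-dimethylpropanoyl)oxy]benzoate | C=C1CC[C@@H]2[C@@](C)(CCC=C(C)C)[C@@H](O)CC[C@@]2(C)[C@@H]1Cc1cc(C(=O)OC)cc(Br)c1OC(=O)C(C)(C)C | intermediate
29 | methyl 3-bromo-5-{[(1R,4aS,5R,6R,8aS)-6-bromo-5,8a-dimethyl-2-methylidene-5-(4-methylpent-3-en-1-yl)decahydronaphthalen-1-yl]methyl}-4-[(2,2-dimethylpropanoyl)oxy]benzoate | C=C1CC[C@@H]2[C@@](C)(CCC=C(C)C)[C@H](Br)CC[C@@]2(C)[C@@H]1Cc1cc(C(=O)OC)cc(Br)c1OC(=O)C(C)(C)C | intermediate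
30 | callophycoic acid H | C=C1CC[C@@H]2[C@@](C)(CCC=C(C)C)[C@H](Br)CC[C@@]2(C)[C@@H]1Cc1cc(C(=O)O)cc(Br)c1O | target

Total step count: 22
Longest linear sequence: 20 steps (steps 1–13 and 16–22); steps 14–15 make the aryl partner.

**Steps most likely to fail**

Step 9. The ynoate is a weak dienophile and the diene is twisted out of its s-cis form, so the cycloaddition may stay slow even under pressure. Control of the diene face by the ring A half-chair may also be incomplete, which would give a mixture of C10 epimers. The fallback ties the dienophile to the C4 side chain (type 2 intramolecular Diels–Alder reaction). From 12, the primary silyl ether is cleaved selectively (HF·pyridine, pyridine, THF, 0 °C) to the dienol F1. Esterification with but-2-ynoic acid (DCC, DMAP, CH2Cl2) should give the dienyl but-2-ynoate F2. Heating in dilute toluene (BHT, 160 °C) should close ring B, the side chain on C4 delivering the ynoate to C10 from its own face. The tether thus reinforces the regiochemistry and fixes the cis relation of the C4 and C10 methyls, giving the bridged nine-membered lactone F3. Methanolysis (NaOMe, MeOH, 50 °C) opens it to the hydroxy ester F4, and silylation (TBSCl, imidazole, DMF) comes back to 14.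

Step 21. At the neopentyl C3, loss of the axial oxyphosphonium group by E2 elimination toward C2, or a 1,2-shift of the antiperiplanar C4 methyl, may outrun backside attack of bromide. The fallback separates activation from displacement. From 28, Tf2O and pyridine (CH2Cl2, −20 °C) should give the axial triflate F5, a discrete and much better leaving group. It is displaced at low temperature by soluble bromide (n-Bu4NBr, toluene, 0 °C → rt) with inversion, coming back to 29.

Step 11. The base may remove a proton from ring carbon C7 in place of the C12 methyl, which after protonation would give the C7=C8 ester, or the dienolate may be protonated at C12 and return 15. The fallback is photochemical deconjugation from 15 (hν 254 nm, 1,2-dimethylimidazole (cat.), hexane, −40 °C). The excited enoate undergoes a 1,5-hydrogen shift that is geometrically possible only from the C12 methyl cis to the ester, giving the photodienol F6. This is protonated at C9 anti to the C10 methyl and comes back to 17.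

**Further compounds**
F1 | step 9 | (1R,2R)-1-[(TBS)oxy]-3-ethenyl-2-(3-hydroxypropyl)-2,4-dimethylcyclohex-3-ene (dienol) | C=CC=1[C@@](C)(CCCO)[C@H](O[Si](C)(C)C(C)(C)C)CCC=1C
F2 | step 9 | 3-[(1R,6R)-6-[(TBS)oxy]-2-ethenyl-1,3-dimethylcyclohex-2-en-1-yl]propyl but-2-ynoate | C=CC=1[C@@](C)(CCCOC(=O)C#CC)[C@H](O[Si](C)(C)C(C)(C)C)CCC=1C
F3 | step 9 | bridged nine-membered lactone of the 5,8-diene (C11 carbonyl joined to the C4 side-chain oxygen) | CC=1CC=C2[C@@](C)(CCCO3)[C@H](O[Si](C)(C)C(C)(C)C)CC[C@@]2(C)C=1C3=O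
F4 | step 9 | methyl (5R,6R,8aR)-6-[(TBS)oxy]-5-(3-hydroxypropyl)-2,5,8a-trimethyl-3,5,6,7,8,8a-hexahydronaphthalene-1-carboxylate | CC=1CC=C2[C@@](C)(CCCO)[C@H](O[Si](C)(C)C(C)(C)C)CC[C@@]2(C)C=1C(=O)OC
F5 | step 21 | axial C3 trifluoromethanesulfonate of 28 | C=C1CC[C@@H]2[C@@](C)(CCC=C(C)C)[C@@H](OS(=O)(=O)C(F)(F)F)CC[C@@]2(C)[C@@H]1Cc1cc(C(=O)OC)cc(Br)c1OC(=O)C(C)(C)C
F6 | step 11 | photodienol of 15 (C12=C8, C9=C11 ketene hemiacetal) | C=C1CC[C@@H]2[C@@](C)(CCCO[Si](C)(C)C(C)(C)C)[C@H](O[Si](C)(C)C(C)(C)C)CC[C@@]2(C)C1=C(O)OC
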